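## Plan

- Feature: numbering the side chain from the ring (C1′ = CH2 on ring carbon C4 of the pyran ring, C2′ = CHOAc, C3′=C4′ = E alkene), C1′–C4′ are the four carbons of a 1,3-diene. The ring carbon and the acetate oxygen therefore sit on the two carbons of its former terminal vinyl group.
- Retrosynthesis: C4–C1′ and C2′–O are cut together, giving a 4-iodo heteroarene, (E)-4,8-dimethylnona-1,3,7-triene and acetate. C4–I is then traced back to C4–CO2H and C4–CO2Me, and C1′=C2′ of the triene to the aldehyde of geranial.
- Forward: the fused six-membered pyran and five-membered carbocycle are not built but taken from genipin and made aromatic (alcohol oxidation, dehydration, dehydrogenation). The ester becomes the acid and then the iodide, a Wittig reaction gives the triene, and the chain is joined to the ring in the last step.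
- Stereochemistry: C2′ (S) is the only stereocentre and is set in the last step by a chiral phosphoramidite on palladium. The E alkene is carried in from geranial, and the stereocentres of genipin are given up on aromatisation.

Key step: step 6

Assumption: the ligand antipode that leads to (S) with acetate as nucleophile can be assigned by a test reaction.

## Route

Step 1
Reactants: 1 genipin, methyl (1R,4aS,7aS)-1-hydroxy-7-(hydroxymethyl)-1,4a,5,7a-tetrahydrocyclopenta[c]pyran-4-carboxylate
Product: 2 10-oxogenipin, methyl (1R,4aS,7aS)-7-formyl-1-hydroxy-1,4a,5,7a-tetrahydrocyclopenta[c]pyran-4-carboxylate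
Conditions: activated MnO2 (15 equiv), EtOAc, rt
Reagents that add atoms: none
Why: Manganese dioxide oxidises the primary allylic alcohol selectively (allylic oxidation), whereas the non-allylic lactol hydroxyl at C1 and the three stereocentres are left untouched.

Step 2
Reactants: 2 10-oxogenipin
Product: 4 methyl 7-formylcyclopenta[c]pyran-4-carboxylate (cerbinal), via dihydro dienol ether 3 (not isolated)
Conditions: TsOH·H2O (5 mol %), PhH, 80 °C, azeotropic removal of water; then DDQ (1.1 equiv), rt
Reagents that add atoms: none
Why: Acid-catalysed E1 dehydration of the lactol (ionisation at C1 assisted by the ring oxygen, loss of H7a) gives the conjugated dienol ether 3, and DDQ then removes the doubly allylic C4a hydride and C5 loses a proton, a dehydrogenative aromatisation driven by formation of the 10 π-electron cyclopenta[c]pyran in which the remaining stereocentre disappears.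

Step 3
Reactants: 4 methyl 7-formylcyclopenta[c]pyran-4-carboxylate
Product: 6 7-formylcyclopenta[c]pyran-4-carboxylic acid, via trimethylstannyl ester 5 (not isolated)
Conditions: Me3SnOH (5 equiv), ClCH2CH2Cl, 80 °C; then 0.5 M HCl work-up
Reagents that add atoms: trimethyltin hydroxide, C[Sn](C)(C)O
Why: Trimethyltin hydroxide delivers hydroxide to the ester carbonyl under neutral conditions (mild methyl ester cleavage through the stannyl ester 5), which avoids free hydroxide that could add to C1 or C3 of the pyran ring or to the aldehyde.

Step 4
Reactants: 6 7-formylcyclopenta[c]pyran-4-carboxylic acid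
Product: 8 4-iodocyclopenta[c]pyran-7-carbaldehyde, via Barton ester 7 (not isolated)
Conditions: N-hydroxypyridine-2-thione (1.1 equiv), DCC (1.1 equiv), PhCl, rt, dark; then CHI3 (3 equiv), AIBN (cat.), 100 °C
Reagents that add atoms: iodoform, IC(I)I (the iodine of 8); N-hydroxypyridine-2-thione, ON1C=CC=CC1=S (thiohydroxamate part of 7 only)
Why: Barton radical decarboxylation: thermolysis of the thiohydroxamate ester 7 starts a chain in which the carboxyl group is lost as CO2 and the resulting C4 σ-radical takes iodine from iodoform, so that iodine enters exactly where the carboxyl group stood and no electrophilic iodinating agent, which would attack the five-membered ring, is needed.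

Step 5
Reactants: 9 geranial, (2E)-3,7-dimethylocta-2,6-dienal (pure E isomer); 10 methyltriphenylphosphonium bromide
Product: 12 (E)-4,8-dimethylnona-1,3,7-triene, via methylenetriphenylphosphorane 11 (not isolated)
Conditions: KOtBu (1.15 equiv), THF, 0 °C; then 9, −78 °C to rt
Reagents that add atoms: none
Why: Wittig methylenation with the non-stabilised ylide 11 takes place only at the aldehyde, and adding the enal to the preformed ylide at low temperature keeps the E trisubstituted alkene from isomerising through the dienolate.

Step 6
Reactants: 8 4-iodocyclopenta[c]pyran-7-carbaldehyde (1 equiv); 12 (E)-4,8-dimethylnona-1,3,7-triene (2 equiv); 13 cesium acetate (3 equiv)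
Product: 14 (2S,3E)-1-(7-formylcyclopenta[c]pyran-4-yl)-4,8-dimethylnona-3,7-dien-2-yl acetate (the target)
Conditions: Pd2(dba)3 (2.5 mol %), O,O′-(1,1′-binaphthalene-2,2′-diyl) N,N-bis(1-phenylethyl)phosphoramidite (6 mol %; diastereomer with the axis opposite in descriptor to both phenylethyl centres, antipode chosen for the (S) configuration at C2′), 4 Å MS, THF, 25 °C
Reagents that add atoms: none
Why: Proposed new method: zerovalent palladium carrying the phosphoramidite adds oxidatively to the C4–I bond of 8, the heteroaryl–palladium iodide inserts the terminal vinyl group of 12 with ring carbon C4 going to C1′, and the metal is left at C2′ as an η3-allyl spanning C2′–C4′, which acetate attacks on the face opposite to palladium to form the C2′–O bond and return zerovalent palladium. The closest known reaction type is the palladium-catalysed three-component coupling of aryl halides, 1,3-dienes and nucleophiles (Heck insertion followed by Tsuji–Trost substitution), which is enantioselective with amines and stabilised carbanions but has not been shown with a carboxylate as the intermolecular nucleophile. No ring is formed in this step. The single new stereocentre C2′ is controlled by the chiral ligand: it selects the face of the vinyl group in the insertion and thus the face of C2′ that palladium occupies, and the anti attack of acetate turns this into the (S) configuration, while a face exchange through a σ-allyl at the fully substituted C4′ is unlikely, which also preserves the E geometry brought in from geranial. The step needs site selectivity among three alkenes (only the terminal vinyl is unhindered and gives a stabilised allyl on insertion), attack at C2′ instead of C4′ (secondary against fully substituted terminus, product with the more substituted alkene) and capture faster than β-hydride elimination or re-ionisation of 14 (excess acetate, precipitation of CsI, low temperature, iodide 8 competing with the allylic acetate for zerovalent palladium). The aldehyde and the pseudoazulene nucleus should be inert to these neutral conditions.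

## Compound list

1 | genipin, methyl (1R,4aS,7aS)-1-hydroxy-7-(hydroxymethyl)-1,4a,5,7a-tetrahydrocyclopenta[c]pyran-4-carboxylate | COC(=O)C1=CO[C@H]([C@H]2[C@@H]1CC=C2CO)O | starting material
2 | 10-oxogenipin, methyl (1R,4aS,7aS)-7-formyl-1-hydroxy-1,4a,5,7a-tetrahydrocyclopenta[c]pyran-4-carboxylate | COC(=O)C1=CO[C@H]([C@H]2[C@@H]1CC=C2C=O)O | intermediate
3 | dihydro dienol ether, methyl (4aS)-7-formyl-4a,5-dihydrocyclopenta[c]pyran-4-carboxylate | COC(=O)C1=COC=C2[C@@H]1CC=C2C=O | intermediate (not isolated)
4 | cerbinal, methyl 7-formylcyclopenta[c]pyran-4-carboxylate | COC(=O)c1cocc2c(C=O)ccc1-2 | intermediate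
5 | trimethylstannyl 7-formylcyclopenta[c]pyran-4-carboxylate | C[Sn](C)(C)OC(=O)c1cocc2c(C=O)ccc1-2 | intermediate (not isolated)
6 | 7-formylcyclopenta[c]pyran-4-carboxylic acid | OC(=O)c1cocc2c(C=O)ccc1-2 | intermediate
7 | Barton ester, 2-thioxopyridin-1(2H)-yl 7-formylcyclopenta[c]pyran-4-carboxylate | O=C(ON1C=CC=CC1=S)c1cocc2c(C=O)ccc1-2 | intermediate (not isolated)
8 | 4-iodocyclopenta[c]pyran-7-carbaldehyde | Ic1cocc2c(C=O)ccc1-2 | intermediate
9 | geranial, (2E)-3,7-dimethylocta-2,6-dienal | O=C/C=C(\C)CCC=C(C)C | starting material
10 | methyltriphenylphosphonium bromide | C[P+](c1ccccc1)(c1ccccc1)c1ccccc1.[Br-] | starting material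
11 | methylenetriphenylphosphorane | C=P(c1ccccc1)(c1ccccc1)c1ccccc1 | intermediate (not isolated)
12 | (E)-4,8-dimethylnona-1,3,7-triene | C=C/C=C(\C)CCC=C(C)C | intermediate
13 | cesium acetate | CC(=O)[O-].[Cs+] | starting material
14 | (2S,3E)-1-(7-formylcyclopenta[c]pyran-4-yl)-4,8-dimethylnona-3,7-dien-2-yl acetate | CC(=O)O[C@H](/C=C(\C)CCC=C(C)C)Cc1cocc2c(C=O)ccc1-2 | target

## Step count and risks

Total steps: 6. Longest linear sequence: 5 (steps 1, 2, 3, 4 and 6; step 5 is the one-step side branch).

Steps most likely to fail:

1. Step 6 (proposed new method). The allyl–palladium intermediate may lose a β-hydrogen (from C1′, the C4′ methyl or C5′) before acetate arrives, acetate may enter at C4′, the allylic acetate may re-ionise under zerovalent palladium so that regio- and enantiopurity erode, or the facial selectivity of the insertion may be poor. The fallback uses known reactions, sets out from 8 and returns at 14, making the C2′–C3′ bond by carbonyl addition instead.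
   - Stille coupling of 8 with (Z)-tributyl(2-ethoxyvinyl)stannane (Pd(PPh3)4, toluene, 90 °C) should give 4-[(Z)-2-ethoxyethenyl]cyclopenta[c]pyran-7-carbaldehyde F1.
   - Brief hydrolysis of the enol ether (1 M HCl, THF, 0 °C) should give the dialdehyde 4-(2-oxoethyl)cyclopenta[c]pyran-7-carbaldehyde F2.
   - Separately, zirconium-catalysed carboalumination of 6-methylhept-5-en-1-yne (C#CCCC=C(C)C; Me3Al, Cp2ZrCl2 cat., CH2Cl2) gives (E)-(2,6-dimethylhepta-1,5-dien-1-yl)dimethylalane F3, which iodine converts in the same flask into (E)-1-iodo-2,6-dimethylhepta-1,5-diene F4.
   - An asymmetric Nozaki–Hiyama–Kishi coupling of F4 with F2 (CrCl2, NiCl2 cat., chiral oxazoline–sulfonamide ligand, Et3N, THF) should take place at the aliphatic aldehyde only, because the ring aldehyde is a far less electrophilic vinylogous formate. With the ligand antipode chosen for S it should give 4-[(2S,3E)-2-hydroxy-4,8-dimethylnona-3,7-dien-1-yl]cyclopenta[c]pyran-7-carbaldehyde F5.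
   - Acetylation (Ac2O, pyridine, DMAP cat., CH2Cl2) then gives 14.

2. Step 4. Loss of CO2 from the aroyloxy radical is slow, so recombination or hydrogen abstraction may return the acid before the C4 radical forms, and iodine released from iodoform on heating may attack the five-membered ring. The fallback sets out from 6 and returns at 8. The chloroenamine 1-chloro-N,N,2-trimethylprop-1-en-1-amine (CH2Cl2, 0 °C) converts 6 under neutral conditions into 7-formylcyclopenta[c]pyran-4-carbonyl chloride F6. Palladium-catalysed decarbonylative iodination (Pd2(dba)3, Xantphos, 1-iodobutane, toluene, about 120 °C), by oxidative addition of the acyl chloride, loss of CO, chloride–iodide exchange and C–I reductive elimination, should then give 8 without any radical or electrophilic iodine.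

3. Step 3. Acyl substitution at the donor-conjugated ester may be sluggish, and a hydroxide-type nucleophile may instead add to C1 or C3 of the pyran ring and open it. The fallback sets out from 4 and returns at 6. LiI (EtOAc, reflux) cleaves the O–CH3 bond by SN2 attack of iodide on the methyl group, a soft nucleophile that cannot open the ring irreversibly, giving lithium 7-formylcyclopenta[c]pyran-4-carboxylate F7. Acidification with dilute HCl gives 6.

## Further compounds

F1 | step 6 | 4-[(Z)-2-ethoxyethenyl]cyclopenta[c]pyran-7-carbaldehyde | CCO/C=C\c1cocc2c(C=O)ccc1-2
F2 | step 6 | 4-(2-oxoethyl)cyclopenta[c]pyran-7-carbaldehyde | O=CCc1cocc2c(C=O)ccc1-2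
F3 | step 6 | (E)-(2,6-dimethylhepta-1,5-dien-1-yl)dimethylalane | C[Al](C)/C=C(\C)CCC=C(C)C
F4 | step 6 | (E)-1-iodo-2,6-dimethylhepta-1,5-diene | I/C=C(\C)CCC=C(C)C
F5 | step 6 | 4-[(2S,3E)-2-hydroxy-4,8-dimethylnona-3,7-dien-1-yl]cyclopenta[c]pyran-7-carbaldehyde | O[C@H](/C=C(\C)CCC=C(C)C)Cc1cocc2c(C=O)ccc1-2
F6 | step 4 | 7-formylcyclopenta[c]pyran-4-carbonyl chloride | O=C(Cl)c1cocc2c(C=O)ccc1-2
F7 | step 3 | lithium 7-formylcyclopenta[c]pyran-4-carboxylate | [Li+].[O-]C(=O)c1cocc2c(C=O)ccc1-2
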